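**Plan**
- Locants: guaianolide numbering. Unprimed atoms belong to the half that carries the C2 carbinol (ring A = cyclopentanone C1–C5, ring B = cycloheptene); primed atoms belong to the spiro half. Ring C is the cyclohexene C2–C1=C10–C14–C15'–C4'.
- Last bond made: C2–C3 of ring A. The tertiary α-ketol C2(OH)–C3(=O), whose carbinol carbon is shared by rings A and C, is an acyloin retron and comes from a ring-C enone carbonyl (C2) plus a C3 aldehyde. The methylenes C4=C15, C11=C13 and C11'=C13' ride through this event as PhSe adducts.
- Before that: ring C (C2–C4', C14–C15') by Diels–Alder reaction of the exocyclic enone of dehydrozaluzanin C with a 2,3-seco-guaianolide vinylketene silyl acetal (C14=C10–C1=C2).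
- The seco diene is made from dehydrozaluzanin C itself (C2 oxygenation, glycol cleavage of C2–C3, redox adjustment to a δ-lactone); dehydrozaluzanin C comes from dehydrocostus lactone in two steps.
- Forward order: rings B, B', A' and both butyrolactones are bought with 1; ring A of one half is opened, ring C is built by cycloaddition, ring A is closed again last.
- Stereochemistry: C5, C6, C7, C1', C5', C6', C7' from 1; C4' from convex-face cycloaddition; C2 from the substrate-controlled acyloin closure.

Key step: step 13

Assumption: (−)-dehydrocostus lactone (1) is bought as the isolated natural product. Stereocentres that are erased later (C3 in 2 and 7; C2 in 5, 6, 7, 10 and 13; C4, C11 and C11' in 16–18) are drawn as the expected isomer or left open.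

**Route**

Step 1
Reactants: 1 (−)-dehydrocostus lactone
Product: 2 3-epizaluzanin C (3α-hydroxy derivative of 1)
Conditions: SeO2 (0.5 equiv), t-BuOOH (2 equiv), CH2Cl2, 23 °C
Reagents that add atoms: tert-butyl hydroperoxide, CC(C)(C)OO (terminal oxidant; its oxygen reaches C3 through the SeO2 catalyst, O=[Se]=O)
Why: Riley allylic oxidation (ene reaction, then [2,3]-sigmatropic shift) should go to the ring CH2 next to the C4(15) exocyclic alkene of ring A, the least hindered allylic methylene; the α-carbinol expected at C3 is erased in step 2.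

Step 2
Reactants: 2 3-epizaluzanin C
Product: 3 dehydrozaluzanin C (3-oxo derivative of 1)
Conditions: Dess–Martin periodinane (1.3 equiv), CH2Cl2, 0 to 23 °C
Reagents that add atoms: none
Why: Dess–Martin oxidation of a secondary allylic alcohol is neutral and should leave the three exocyclic alkenes and the lactone untouched.

Step 3
Reactants: 3 dehydrozaluzanin C
Product: 4 C2=C3 trimethylsilyl enol ether of 3 (3-silyloxy-2,4(15)-diene)
Conditions: TMSOTf (1.2 equiv), Et3N (2 equiv), CH2Cl2, −78 to 0 °C; filtration through Celite with pentane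
Reagents that add atoms: trimethylsilyl trifluoromethanesulfonate, C[Si](C)(C)OS(=O)(=O)C(F)(F)F
Why: Soft enolisation (silyl triflate, tertiary amine) can only use the C2 hydrogens, the sole α-hydrogens of the cross-conjugated ketone, so one 2-silyloxy diene should form and the base-sensitive α-methylene lactone is spared.

Step 4
Reactants: 4 silyl enol ether
Product: 6 2α-hydroxydehydrozaluzanin C, via silyloxy epoxide 5 (not isolated)
Conditions: dimethyldioxirane (1.05 equiv, acetone), CH2Cl2, −78 °C; then 1 M HCl (cat.), THF–H2O, 0 °C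
Reagents that add atoms: dimethyldioxirane, CC1(C)OO1
Why: Rubottom oxidation: the dioxirane should epoxidise the most electron-rich alkene, the silyl enol ether C2=C3, from the convex α face, and acid opens the silyloxy epoxide to the α-hydroxy ketone; the C2 carbinol configuration is of no consequence.

Step 5
Reactants: 6 2α-hydroxydehydrozaluzanin C
Product: 7 2α,3β-dihydroxyguaia-4(15),10(14),11(13)-trien-12,6-olide
Conditions: NaBH4, CeCl3·7H2O, MeOH, −78 °C
Reagents that add atoms: none
Why: Luche reduction should give clean 1,2-reduction of the enone carbonyl, hydride arriving on the convex α face (3β-ol expected), without touching the lactone; either C3 epimer serves.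

Step 6
Reactants: 7 2α,3β-diol
Product: 8 2,3-seco dialdehyde (C2 aldehyde on C1, 1-formylvinyl group on C5)
Conditions: Pb(OAc)4 (1.1 equiv), CH2Cl2, 0 °C
Reagents that add atoms: none
Why: Criegee glycol cleavage with Pb(OAc)4 accepts cis and trans cyclopentane-1,2-diols alike and should open ring A between C2 and C3 under anhydrous, non-basic conditions that spare the β,γ-unsaturated aldehyde.

Step 7
Reactants: 8 seco dialdehyde
Product: 10 δ-lactol (cyclic hemiacetal between O3 and C2; anomers), via seco hydroxy aldehyde 9 (not isolated)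
Conditions: NaBH4 (0.3 equiv), CeCl3·7H2O (1 equiv), EtOH–H2O, −15 °C
Reagents that add atoms: none
Why: Luche-type chemoselective reduction: in aqueous ethanol with CeCl3 the unconjugated C2 aldehyde is held as its hydrate or hemiacetal while the conjugated C3 aldehyde is reduced, and the new allylic alcohol should then add to the C2 aldehyde to give the six-membered lactol.

Step 8
Reactants: 10 δ-lactol
Product: 11 δ-lactone (ring O3–C2(=O)–C1–C5–C4(=CH2)–C3H2)
Conditions: Ag2CO3 on Celite, benzene, 80 °C
Reagents that add atoms: none
Why: Fétizon oxidation converts lactols into lactones on a neutral surface and should not touch the alkenes or the α-methylene lactone.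

Step 9
Reactants: 11 δ-lactone
Product: 12 cyclic vinylketene tert-butyldimethylsilyl acetal (C14H2=C10–C1=C2(OTBS)–O3)
Conditions: TBSOTf (1.1 equiv), Et3N (2 equiv), CH2Cl2, −78 to 0 °C; filtration through Celite with pentane, used crude
Reagents that add atoms: tert-butyldimethylsilyl trifluoromethanesulfonate, CC(C)(C)[Si](C)(C)OS(=O)(=O)C(F)(F)F
Why: Soft enolisation of the lactone at C1, whose hydrogen is both α to the carbonyl and allylic, should give the vinylketene silyl acetal; C2 and C14 are held cis across the C1–C10 ring bond, so the diene is locked s-cis.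

Step 10
Reactants: 12 vinylketene silyl acetal; 3 dehydrozaluzanin C (1.5 equiv)
Product: 14 hydroxy enedione (ring C cyclohexenone spiro-linked at C4'; C5 bears 3-hydroxyprop-1-en-2-yl), via spiro silyl ketal 13 (not isolated)
Conditions: toluene, 23 to 45 °C; then 1 M HCl, THF, 0 °C
Reagents that add atoms: none
Why: Diels–Alder reaction of an electron-rich 1,1-dioxygenated diene with an exocyclic enone: the unsubstituted terminus C14 should bond to the β-carbon C15' and C2 to C4', the diene adds to the convex α face of the cis-fused hydroazulenone (the face of H1' and H5') and so sets the spiro centre C4', and mild acid then unravels the silyl ketal to the C2 ketone and the C3 alcohol.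

Step 11
Reactants: 14 hydroxy enedione
Product: 15 keto enal (C3 aldehyde conjugated to C4=C15)
Conditions: Dess–Martin periodinane (1.3 equiv), CH2Cl2, 0 °C
Reagents that add atoms: none
Why: Dess–Martin oxidation of the primary allylic alcohol to the enal runs under slightly acidic conditions, which should avoid the base-triggered retro-Claisen opening that the hydroxy diketone could suffer through its hemiketal.

Step 12
Reactants: 15 keto enal
Product: 16 tris(phenylselenide) keto aldehyde (PhSe on C15, C13 and C13')
Conditions: PhSeH (3.3 equiv), Et3N (0.1 equiv), CH2Cl2, 0 °C, argon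
Reagents that add atoms: benzeneselenol, [SeH]c1ccccc1
Why: Seleno-Michael addition: the soft selenolate should add to the three unhindered exocyclic acceptors (C15, C13, C13') but not to the tetrasubstituted C1=C10 enone, which turns the enal into an ordinary aliphatic aldehyde and removes every Michael acceptor before the carbene step; the new centres at C4, C11 and C11' are erased in step 14.

Step 13
Reactants: 16 tris(phenylselenide) keto aldehyde
Product: 17 ring-A α-ketol tris(phenylselenide)
Conditions: 2-(pentafluorophenyl)-6,7-dihydro-5H-pyrrolo[2,1-c][1,2,4]triazol-2-ium tetrafluoroborate (0.2 equiv), i-Pr2NEt (0.2 equiv), CH2Cl2, 23 °C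
Reagents that add atoms: none
Why: The carbene adds to the C3 aldehyde and a proton shift gives the Breslow intermediate, whose nucleophilic C3 attacks the C2 carbonyl of ring C; proton transfer and loss of the carbene leave the C3 ketone and the tertiary C2 carbinol, a redox-neutral isomerisation. The closest known reaction type is the carbene-catalysed intramolecular crossed aldehyde–ketone benzoin (acyloin) cyclisation that gives five- and six-membered cyclic tertiary α-ketols. Ring A closes through the C2–C3 bond in a 5-exo-trig mode, with the carbonyl oxygen outside the new ring. The new centre C2 is controlled by the substrate: H5 lies on the α face, so the C4–C3 arm on C5 should reach the carbonyl from the β face, and at the neighbouring spiro carbon C4' that face carries only the flat C3' carbonyl whereas the α face is blocked by C5' and ring B'; the oxygen is therefore pushed to the α face, cis to H5, as in the target. The step needs chemoselectivity for C2 over the C3' ketone and for 1,2-addition over Stetter or homoenolate channels: attack at C3' would need a seven-membered ring, conjugate attack at the fully substituted C10 would be 5-endo, and the three Michael acceptors are masked as selenides. A weak amine base in catalytic amount should keep the retro-aldol opening of the new β-hydroxy ketone (C2–C4'–C3') and the loss of selenolate from C15 at bay, and the two C4 epimers converge after step 14.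

Step 14
Reactants: 17 α-ketol tris(phenylselenide)
Product: 19 CNP0269880.2 (target), via tris-selenoxide 18 (not isolated)
Conditions: mCPBA (3.05 equiv), CH2Cl2, −78 °C; then pyridine, −78 to 23 °C
Reagents that add atoms: none
Why: Selenoxide syn-elimination: each selenium sits on a primary carbon with a single β-hydrogen (H4, H11, H11'), so only the three exocyclic methylenes can form, at low temperature and without strong base that would endanger the β-hydroxy ketone.

**Compound list**

1 | (−)-dehydrocostus lactone, (1αH,5αH,6βH,7αH)-guaia-4(15),10(14),11(13)-trien-12,6-olide | C=C1CC[C@H]2C(=C)CC[C@H]3C(=C)C(=O)O[C@@H]3[C@H]21 | starting material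
2 | 3-epizaluzanin C (3α-hydroxy-1) | C=C1[C@H](O)C[C@H]2C(=C)CC[C@H]3C(=C)C(=O)O[C@@H]3[C@H]21 | intermediate
3 | dehydrozaluzanin C (3-oxo-1) | C=C1C(=O)C[C@H]2C(=C)CC[C@H]3C(=C)C(=O)O[C@@H]3[C@H]21 | intermediate
4 | 3-(trimethylsilyloxy)guaia-2,4(15),10(14),11(13)-tetraen-12,6-olide | C=C1C(O[Si](C)(C)C)=C[C@H]2C(=C)CC[C@H]3C(=C)C(=O)O[C@@H]3[C@H]21 | intermediate
5 | 2α,3α-epoxy-3-(trimethylsilyloxy)guaia-4(15),10(14),11(13)-trien-12,6-olide | C=C1[C@]2(O[Si](C)(C)C)O[C@@H]2[C@H]2C(=C)CC[C@H]3C(=C)C(=O)O[C@@H]3[C@H]21 | intermediate
6 | 2α-hydroxydehydrozaluzanin C (2α-hydroxy-3-oxo) | C=C1C(=O)[C@H](O)[C@H]2C(=C)CC[C@H]3C(=C)C(=O)O[C@@H]3[C@H]21 | intermediate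
7 | 2α,3β-dihydroxyguaia-4(15),10(14),11(13)-trien-12,6-olide | C=C1[C@@H](O)[C@H](O)[C@H]2C(=C)CC[C@H]3C(=C)C(=O)O[C@@H]3[C@H]21 | intermediate
8 | 2,3-seco dialdehyde: 10-methylene cycloheptane with trans-fused α-methylene-γ-butyrolactone (H6β, H7α), CHO on C1 (1αH), 1-formylvinyl on C5 (5αH) | O=C[C@H]1C(=C)CC[C@H]2C(=C)C(=O)O[C@@H]2[C@H]1C(=C)C=O | intermediate
9 | seco hydroxy aldehyde (8 with C3 as CH2OH) | O=C[C@H]1C(=C)CC[C@H]2C(=C)C(=O)O[C@@H]2[C@H]1C(=C)CO | intermediate
10 | δ-lactol: cyclic hemiacetal O3–C2 of 9, cis-fused at C1–C5, anomers | OC1OCC(=C)[C@H]2[C@@H]1C(=C)CC[C@H]1C(=C)C(=O)O[C@@H]12 | intermediate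
11 | δ-lactone: 2,3-seco-2-oic acid O3-lactone, 4(15)-, 10(14)- and 11(13)-methylenes retained | O=C1OCC(=C)[C@H]2[C@@H]1C(=C)CC[C@H]1C(=C)C(=O)O[C@@H]12 | intermediate
12 | vinylketene tert-butyldimethylsilyl acetal of 11 (C2(OTBS)(O3)=C1, C10=C14H2, 5αH) | CC(C)(C)[Si](C)(C)OC1=C2C(=C)CC[C@H]3C(=C)C(=O)O[C@@H]3[C@H]2C(=C)CO1 | intermediate
13 | Diels–Alder adduct: ring C closed, C2 a mixed silyl ketal (OTBS and O3), C1=C10, spiro C4' | C=C1COC2(O[Si](C)(C)C(C)(C)C)C3=C(CC[C@H]4C(=C)C(=O)O[C@@H]4[C@@H]13)CC[C@]21C(=O)C[C@H]2C(=C)CC[C@H]3C(=C)C(=O)O[C@@H]3[C@H]21 | intermediate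
14 | hydroxy enedione: ring C cyclohexenone (C2=O, C1=C10) spiro at C4' to the cyclopentanone of the primed half; C5 (5αH) bears 3-hydroxyprop-1-en-2-yl | O=C1C2=C(CC[C@H]3C(=C)C(=O)O[C@@H]3[C@H]2C(=C)CO)CC[C@]14C(=O)C[C@H]5C(=C)CC[C@H]6C(=C)C(=O)O[C@@H]6[C@H]54 | intermediate
15 | keto enal (14 with C3 as aldehyde) | O=C1C2=C(CC[C@H]3C(=C)C(=O)O[C@@H]3[C@H]2C(=C)C=O)CC[C@]14C(=O)C[C@H]5C(=C)CC[C@H]6C(=C)C(=O)O[C@@H]6[C@H]54 | intermediate
16 | tris(phenylselenide) keto aldehyde: PhSeCH2 at C4 (epimers), C11 and C11' (H11 and H11' β expected) | O=C1C2=C(CC[C@H]3[C@H](C[Se]c7ccccc7)C(=O)O[C@@H]3[C@H]2C(C[Se]c8ccccc8)C=O)CC[C@]14C(=O)C[C@H]5C(=C)CC[C@H]6[C@H](C[Se]c9ccccc9)C(=O)O[C@@H]6[C@H]54 | intermediate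
17 | ring-A α-ketol tris(phenylselenide): target skeleton with C15, C13, C13' as CH2SePh and H at C4, C11, C11' | c7ccccc7[Se]CC1C(=O)[C@]2(O)C3=C(CC[C@H]4[C@H](C[Se]c8ccccc8)C(=O)O[C@@H]4[C@@H]13)CC[C@]21C(=O)C[C@H]2C(=C)CC[C@H]3[C@H](C[Se]c9ccccc9)C(=O)O[C@@H]3[C@H]21 | intermediate
18 | tris(selenoxide) of 17 | c7ccccc7[Se](=O)CC1C(=O)[C@]2(O)C3=C(CC[C@H]4[C@H](C[Se](=O)c8ccccc8)C(=O)O[C@@H]4[C@@H]13)CC[C@]21C(=O)C[C@H]2C(=C)CC[C@H]3[C@H](C[Se](=O)c9ccccc9)C(=O)O[C@@H]3[C@H]21 | intermediate
19 | CNP0269880.2 | C=C1C(=O)[C@]2(O)C3=C(CC[C@H]4C(=C)C(=O)O[C@@H]4[C@@H]13)CC[C@]21C(=O)C[C@H]2C(=C)CC[C@H]3C(=C)C(=O)O[C@@H]3[C@H]21 | target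

**Totals**

Total step count: 14. Longest linear sequence: 14 steps (1 to 19); compound 3 is used twice, as precursor of the diene in step 3 and as dienophile in step 10.

**Steps most likely to fail**

Step 13. The Breslow intermediate of the α-branched aldehyde may form slowly, C3 may add to the wrong face of the C2 carbonyl, or the base may open the new β-hydroxy ketone by retro-aldol cleavage of C2–C4'. The fallback sets out from 16 and replaces the redox-neutral umpolung by a reductive coupling and re-oxidation. SmI2 (THF, −78 °C) should effect the intramolecular ketone–aldehyde pinacol cyclisation to the cis-2,3-diol, the pinacol diol tris(phenylselenide) F1, under the same tether control. Parikh–Doering oxidation (SO3·pyridine, DMSO, i-Pr2NEt) of the secondary C3 carbinol, which the tertiary C2 carbinol cannot follow, comes back to the route at 17.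

Step 10. The very nucleophilic ketene acetal may react stepwise (Mukaiyama–Michael addition that stops before the C2–C4' bond closes), may be hydrolysed back to the lactone, or may add to the lactone methylene instead of the enone. The fallback sets out from lactol 10. Acid-catalysed dehydration (PPTS, toluene, molecular sieves, 80 °C) should give the less polarised cyclic dienol ether F2, again locked s-cis with its oxygen outside. Thermal cycloaddition with 3 (toluene, 80 °C) should give the cyclic bis-allylic ether adduct F3, which cannot fragment. DDQ in wet CH2Cl2 should abstract hydride from C2–H (activated by the ring oxygen and the tetrasubstituted C1=C10 alkene); hydrolysis of the oxocarbenium ion comes back to the route at 14.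

Step 7. Chemoselectivity between the two aldehydes may be lost, by over-reduction to the diol or by reduction of the unconjugated carbonyl, which would lead to the regioisomeric lactol. The fallback sets out from 8 and separates protection, reduction and release. Selective acetalisation of the unconjugated aldehyde (HC(OMe)3, CeCl3·7H2O, MeOH, 0 °C) should give the C2 dimethyl acetal enal F4. NaBH4 (MeOH, −40 °C) then reduces the only free aldehyde to the acetal allylic alcohol F5. PPTS in wet acetone releases the C2 aldehyde, which closes on the C3 hydroxyl and comes back to the route at 10.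

**Further compounds**

F1 | step 13 | pinacol diol tris(phenylselenide): 17 with C3 as CH(OH), cis to the C2 hydroxyl | c7ccccc7[Se]CC1C(O)[C@]2(O)C3=C(CC[C@H]4[C@H](C[Se]c8ccccc8)C(=O)O[C@@H]4[C@@H]13)CC[C@]21C(=O)C[C@H]2C(=C)CC[C@H]3[C@H](C[Se]c9ccccc9)C(=O)O[C@@H]3[C@H]21
F2 | step 10 | cyclic dienol ether: 12 with H in place of OTBS at C2 | C1=C2C(=C)CC[C@H]3C(=C)C(=O)O[C@@H]3[C@H]2C(=C)CO1
F3 | step 10 | cyclic bis-allylic ether adduct: 13 with H in place of OTBS at C2 | C=C1COC2C3=C(CC[C@H]4C(=C)C(=O)O[C@@H]4[C@@H]13)CC[C@]21C(=O)C[C@H]2C(=C)CC[C@H]3C(=C)C(=O)O[C@@H]3[C@H]21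
F4 | step 7 | C2 dimethyl acetal of dialdehyde 8, C3 enal free | COC(OC)[C@H]1C(=C)CC[C@H]2C(=C)C(=O)O[C@@H]2[C@H]1C(=C)C=O
F5 | step 7 | C2 dimethyl acetal with C3 as allylic CH2OH | COC(OC)[C@H]1C(=C)CC[C@H]2C(=C)C(=O)O[C@@H]2[C@H]1C(=C)CO
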